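## Analysis of the target

The target is a labdane: a trans-fused decalin (rings A and B) with a gem-dimethyl group at C4, an angular methyl at C10 and, on C9, a five-carbon chain that ends in a tertiary allylic alcohol. It is the 6α-angelate of a 6α-hydroxysclareol. There are six stereocentres: C5 (S), C6 (S), C8 (R), C9 (R) and C10 (S) in the rings and C13 (R) in the chain. In ring terms these are 5α-H, an equatorial 6α-oxygen, an equatorial 8α-hydroxyl with an axial 8β-methyl, 9α-H with an equatorial side chain, and a 10β-methyl. The ring centres form two contiguous sets (C5–C6 and C8–C9–C10) around the quaternary C10 and can be related to one another, but C13 is three bonds from the ring and is beyond substrate control. The sensitive groups are the (Z)-2-methylbut-2-enoate, which isomerises to the E ester and is cleaved by hydrides, and the tertiary allylic alcohol, which ionises under acid and, with the C8 hydroxyl, closes to cyclic ethers. The hard points are the quaternary C10 next to C9, the hindered 6α position beside C4, and the equatorial C8 carbinol, which cannot be made by adding a methyl nucleophile to a C8 ketone because attack comes from the α face. The strategy rests on C9 lying between the oxygenated C8 and C11: it can be the α-carbon of a β-keto ester (C8 ketone, C11 ester). Dihydro-β-ionone (1) already holds ring A, C6, C7, C8 and the tetrasubstituted C5=C10 alkene, so one C9–C10 bond closes ring B.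

## Retrosynthetic reasoning

C6–O acyl bond. The angelate is removed first, because it would not survive hydride, strong base or electrophilic oxidants. This leads to triol 28 and angelic acid 29; 28 has one secondary and two tertiary hydroxyls, so the esterification needs no protecting group.

C8–O and C17–H. The equatorial tertiary alcohol of 28 is traced to spiro-epoxide 27 and from there to the exocyclic alkene of 26. Epoxidation from the α face, away from the axial C10 methyl, followed by hydride attack at the primary C17 gives the 8α-ol. The alkene is kept until this point so that no free C8 hydroxyl is present while C13 is still an epoxide carbon.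

C13. The tertiary allylic alcohol of 26 comes from epoxy iodide 25 by reductive opening, and 25 from epoxy alcohol 24. The C13–O bond is therefore made by Sharpless epoxidation of the (E)-allylic alcohol 23, which sets the remote centre by reagent control.

C11–C12. Allylic alcohol 23 is cut between C11 and C12, through 22 and 21, into the drimane sulfone 16 and the allylic bromide 20. The sulfone makes the hindered C11 a nucleophile, and the (E)-trisubstituted alkene is bought ready-made with 20, which comes from prenol 17 through 18 and 19.

C11 oxidation level. Sulfone 16 goes back through sulfide 15 to alcohol 14, and 14 to ester 13. Reduction of 13 also releases the auxiliary 4.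

C9–H. The β,γ-unsaturated ester 13 is the deconjugated isomer of enoate 11. The forward step has to take a proton from the C12 methyl and return one to C9 from the α face (through dienolate 12), which sets 9α-H.

C6–O and C5–H. Silyl ether 11 comes from alcohol 10, and 10 from diene ester 8 by syn addition of H and OH (through borane 9) to the C5=C6 alkene from the α face. This makes the trans ring fusion and the equatorial 6α-oxygen together.

C8–C12. The C8 methyl of 8 is cut to enol triflate 7, made from β-keto ester 6. The C8 ketone is thus used twice, first to carry the radical and then to carry the methyl group.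

C9–C10, the key disconnection. Bicyclic keto ester 6 is opened between C9 and C10 to the monocyclic keto ester 5. The forward reaction must form the quaternary C10 with the right absolute configuration and leave a C5=C6 alkene as the handle for C6.

Precursor. Ester 5 is cut at the ester oxygen into methyl ester 3 and the auxiliary 4, and 3 at C9–C11 into dihydro-β-ionone 1 and dimethyl carbonate 2.

## Alternatives that were turned down

Alternative 1: Here C4–C5, C9–C10 and the C8–O bond are cut together, which unfolds both rings into the acyclic (S)-silyloxy trienone A1, a farnesylacetone that already carries the future C6 oxygen. In the forward sense Hg(OTf)2·PhNMe2 would activate the terminal alkene of A1, a cationic cascade would close rings A and B, the ketone oxygen would trap the C8 cation, and NaBH4 would replace mercury by hydrogen to give the cyclic enol ether A2. In its favour, one operation makes both rings, the quaternary C10 and four stereocentres with the trans–anti relationships of a chair–chair cascade, and the C8–O bond arrives with the right configuration. On step economy it is clearly stronger than the chosen route. Against it, the absolute sense of the whole cascade depends on one allylic stereocentre. That silyloxy group sits next to the nucleophilic C5=C10 alkene, lowers its reactivity inductively and can itself ionise under the electrophilic conditions. A2 also still lacks C14, C15 and the C13 centre, which would have to come from a vinyl addition that the ring cannot steer. The chosen strategy gives up the cascade and pays in steps. In return it places the C6 oxygen only after the skeleton exists, takes its absolute configuration from a recoverable auxiliary, and sets C13 by reagent control.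

Alternative 2: Here C9–C11 and C10–C20 are cut on a preformed ring B. The silylated p-cresol quinol A3 would take the ketal-bearing Grignard reagent A4 at one of its two enantiotopic enone arms under CuBr·SMe2 and a chiral ferrocenyl diphosphine, anti to the silyloxy group, and the enolate would be methylated to give enone A5 with C8, C9 and C10 set. In its favour, the asymmetric induction is catalytic, the C8 tertiary oxygen has the right configuration from the first step, and the C11–C16 chain arrives intact. On these points it is stronger. Against it, A5 is only ring B. Ring A with its gem-dimethyl C4 must still be annulated onto C5 and C10, C10 must be made quaternary by a second alkylation beside a branched centre, and the ring fusion must then be controlled. The enone must be converted into a C6 alcohol while C7 loses its function. The C8 silyloxy group is vinylogously β to the C5 carbonyl, so each enolisation invites elimination and rearomatisation. C13 again remains open. The chosen strategy gets the whole bicyclic carbon skeleton, with both quaternary carbons, in three steps from a terpenoid ketone and needs no annulation.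

Alternative 3: Here C5–C10 and C8–C9 are cut. The triene A6 carries a 1,3-bis(silyloxy)diene (C5=C6–C7=C8) tethered through C1–C4 to an E-enoyl oxazolidinone (C9=C10). Under Cu(t-Bu-box)(SbF6)2, a bis(oxazoline) complex of divalent copper, it would undergo an intramolecular Diels–Alder reaction to the trans-fused adduct A7. In its favour, both rings, four stereocentres and both ring oxygens (C6 as a silyl enol ether, C8 as a tertiary silyl ether) come from one catalytic enantioselective step, and C11 arrives as an acyl group. It is the most convergent of the four plans. Against it, the dienophile carbon C10 is β,β-disubstituted, a class that reacts sluggishly with chelating copper catalysts. The diene terminus C8 is fully substituted and must hold its silyloxy group on the inside to give the 8α-oxygen, which disfavours the s-cis conformer. C5 is neopentyl, and an electron-rich bis(silyloxy)diene under a cationic Lewis acid is prone to stepwise Mukaiyama–Michael addition or desilylation. After unmasking of the C6 carbonyl, hydride delivery from the open α face would give the axial 6β-alcohol, so the equatorial 6α-oxygen would need a thermodynamic reduction. A6, with three defined alkene geometries, is itself a multi-step target. The chosen strategy forms only one bond in its key step, but from a precursor made in two steps, and its 6α-oxygen arrives together with the 5α-hydrogen in one syn addition.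

Key step: step 3

Remark on numbering: labdane numbering is used (C17 on C8, C18 and C19 on C4, C20 on C10); the bicyclic intermediates are named as drimanes, in which these carbons are C12, C13, C14 and C15, and C1–C11 are the same in both.

Assumption: the (1R,2S,5R) auxiliary is taken to give the 10β-methyl series, as the chelated chair model of the ring closure predicts; the opposite sense would be answered with the enantiomeric auxiliary.

## Route

Step 1
Reactants: 1 dihydro-β-ionone, 2 dimethyl carbonate
Product: 3 methyl 3-oxo-5-(2,6,6-trimethylcyclohex-1-en-1-yl)pentanoate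
Conditions: NaH, THF, reflux; then AcOH
Reagents that add atoms: none
Why: Claisen-type C-acylation of the ketone enolate with a carbonate; acylation occurs at the less hindered methyl terminus, and the product is held as its stabilised enolate until the acidic quench.

Step 2
Reactants: 3 methyl 3-oxo-5-(2,6,6-trimethylcyclohex-1-en-1-yl)pentanoate, 4 (−)-8-phenylmenthol
Product: 5 (1R,2S,5R)-8-phenylmenthyl 3-oxo-5-(2,6,6-trimethylcyclohex-1-en-1-yl)pentanoate
Conditions: DMAP (cat.), toluene, reflux, 4 Å MS (MeOH removed)
Reagents that add atoms: none
Why: Transesterification of a β-keto ester, which proceeds through the enol/acylketene manifold and therefore accepts a hindered secondary alcohol; removal of methanol drives it.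

Step 3
Reactants: 5 (1R,2S,5R)-8-phenylmenthyl 3-oxo-5-(2,6,6-trimethylcyclohex-1-en-1-yl)pentanoate
Product: 6 8-phenylmenthyl 8-oxo-12-nordrim-5-en-11-oate (9α-H, 10β-methyl)
Conditions: Mn(OAc)3·2H2O (2.2 equiv), Cu(OAc)2·H2O (1 equiv), Yb(OTf)3 (1 equiv), CF3CH2OH, 0 °C → rt, degassed
Reagents that add atoms: none
Why: Mn(OAc)3 turns the Yb(OTf)3-chelated β-keto ester into its manganese enolate, and one-electron oxidation gives the electrophilic C9 radical. This radical adds 6-endo-trig to C10 of the electron-rich ring A alkene and closes ring B through a chair with the C8 carbonyl inside the ring, the mode such α-keto radicals prefer over 5-exo attack at C5. The tertiary C5 radical is captured by Cu(OAc)2 as an alkylcopper species of trivalent copper; β-hydride loss can only go toward C6 because C4 and C10 carry no hydrogen, so the C5=C6 alkene should form as one regioisomer, and monovalent copper is returned to the divalent state by Mn(OAc)3. The closest known reaction is the Mn(OAc)3/Cu(OAc)2 oxidative free-radical cyclisation of unsaturated β-keto esters, including lanthanide-assisted versions with 8-phenylmenthyl esters. C10 is the centre that counts: chelation holds the two carbonyls syn, the phenyl group of the auxiliary covers one face of the C9 radical, and the alkene approaches the other face with the ester equatorial, which for the (1R,2S,5R) auxiliary should place the C10 methyl β. C9 settles to the equatorial β-ester by enolisation and is flattened again in step 4. The step needs facial selectivity (auxiliary), 6-endo closure (ketone in the ring) and alkene formation ahead of further oxidation (the product enolises slowly beside the quaternary C10); the C10 epimers are diastereomers and should be separable.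

Step 4
Reactants: 6 8-phenylmenthyl 8-oxo-12-nordrim-5-en-11-oate
Product: 7 8-phenylmenthyl 8-(trifluoromethylsulfonyloxy)-12-nordrima-5,8-dien-11-oate
Conditions: NaH, THF, 0 °C; PhNTf2, rt; aq. NH4Cl
Reagents that add atoms: N-phenylbis(trifluoromethanesulfonimide), O=S(=O)(N(c1ccccc1)S(=O)(=O)C(F)(F)F)C(F)(F)F
Why: Enol triflate formation from a cyclic β-keto ester; deprotonation at C9 gives the chelated enolate, which is sulfonylated on the ketone oxygen.

Step 5
Reactants: 7 8-phenylmenthyl 8-(trifluoromethylsulfonyloxy)-12-nordrima-5,8-dien-11-oate
Product: 8 8-phenylmenthyl drima-5,8-dien-11-oate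
Conditions: MeMgBr, Fe(acac)3 (5 mol %), THF/NMP, −30 °C
Reagents that add atoms: methylmagnesium bromide, C[Mg]Br
Why: Iron-catalysed cross-coupling of an alkenyl triflate with a methyl Grignard reagent; β-sulfonyloxy enoates couple at low temperature faster than the hindered ester is attacked. This installs C12.

Step 6
Reactants: 8 8-phenylmenthyl drima-5,8-dien-11-oate
Product: 10 8-phenylmenthyl 6α-hydroxydrim-8-en-11-oate, via C6 alkylborane 9 (not isolated)
Conditions: BH3·THF, THF, 0 °C → rt; then NaOH, H2O2, 0 °C → rt
Reagents that add atoms: borane–tetrahydrofuran, B.C1CCOC1 (boron of 9); hydrogen peroxide, OO (oxygen of 10)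
Why: Brown hydroboration–oxidation; boron goes to the less substituted C6 and, with its hydrogen, to the α face opposite the axial methyls on C10 and C4, so syn addition should give 5α-H and, after retentive oxidation, 6α-OH. The tetrasubstituted, electron-poor C8=C9 enoate is left alone, as in the α-face hydroboration of Δ5 steroids.

Step 7
Reactants: 10 8-phenylmenthyl 6α-hydroxydrim-8-en-11-oate
Product: 11 8-phenylmenthyl 6α-(tert-butyldimethylsilyloxy)drim-8-en-11-oate
Conditions: TBSOTf, 2,6-lutidine, CH2Cl2, 0 °C
Reagents that add atoms: tert-butyldimethylsilyl trifluoromethanesulfonate, CC(C)(C)[Si](C)(C)OS(=O)(=O)C(F)(F)F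
Why: Silylation of a hindered secondary alcohol with a silyl triflate; the ether survives strong base, hydride, peroxide and organolithium in the following steps.

Step 8
Reactants: 11 8-phenylmenthyl 6α-(tert-butyldimethylsilyloxy)drim-8-en-11-oate
Product: 13 8-phenylmenthyl 6α-(tert-butyldimethylsilyloxy)drim-8(12)-en-11-oate, via lithium dienolate 12 (not isolated)
Conditions: LiN(iPr)2, HMPA, THF, −78 °C; then AcOH, −78 °C
Reagents that add atoms: lithium diisopropylamide, [Li+].CC(C)[N-]C(C)C (lithium of 12)
Why: Deconjugative protonation of an α,β-unsaturated ester; the carbonyl-bound amide base removes a proton from the γ-methyl C12, which is syn to the ester, whereas C7 is anti. Kinetic protonation of 12 at the α-carbon C9 from the α face, away from the C10 methyl, should give the 9α-H ester with the exocyclic alkene.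

Step 9
Reactants: 13 8-phenylmenthyl 6α-(tert-butyldimethylsilyloxy)drim-8(12)-en-11-oate
Product: 14 6α-(tert-butyldimethylsilyloxy)drim-8(12)-en-11-ol
Conditions: LiAlH4, THF, 0 °C → reflux; aq. NaOH work-up
Reagents that add atoms: none
Why: Hydride reduction of the ester to the primary alcohol; the auxiliary 4 is set free and recovered, and the isolated alkene and silyl ether are inert.

Step 10
Reactants: 14 6α-(tert-butyldimethylsilyloxy)drim-8(12)-en-11-ol
Product: 15 6α-(tert-butyldimethylsilyloxy)-11-(phenylthio)drim-8(12)-ene
Conditions: PhSSPh, n-Bu3P, pyridine, 60 °C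
Reagents that add atoms: diphenyl disulfide, c1ccccc1SSc1ccccc1
Why: Hata reaction; the alcohol is activated as an alkoxyphosphonium ion and displaced at the primary C11 by thiolate, a nucleophile strong enough for a β-branched carbon.

Step 11
Reactants: 15 6α-(tert-butyldimethylsilyloxy)-11-(phenylthio)drim-8(12)-ene
Product: 16 6α-(tert-butyldimethylsilyloxy)-11-(phenylsulfonyl)drim-8(12)-ene
Conditions: (NH4)6Mo7O24·4H2O (cat.), 30% H2O2, EtOH, 0 °C → rt
Reagents that add atoms: hydrogen peroxide, OO
Why: Molybdate-catalysed peroxide oxidation of sulfide to sulfone, which is chemoselective for sulfur over a 1,1-disubstituted alkene.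

Step 12
Reactants: 17 prenol
Product: 18 tert-butyldimethyl(3-methylbut-2-en-1-yloxy)silane
Conditions: TBSCl, imidazole, CH2Cl2, rt
Reagents that add atoms: tert-butyldimethylsilyl chloride, CC(C)(C)[Si](C)(C)Cl
Why: Standard silylation of a primary allylic alcohol.

Step 13
Reactants: 18 tert-butyldimethyl(3-methylbut-2-en-1-yloxy)silane
Product: 19 (E)-4-(tert-butyldimethylsilyloxy)-2-methylbut-2-en-1-ol
Conditions: SeO2 (cat.), t-BuOOH, CH2Cl2, rt
Reagents that add atoms: tert-butyl hydroperoxide, CC(C)(C)OO (net oxygen source, delivered through SeO2)
Why: Riley allylic oxidation in its catalytic form; the ene reaction and [2,3]-shift take place at the methyl group trans to the chain of a trisubstituted alkene and should give the (E)-allylic alcohol.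

Step 14
Reactants: 19 (E)-4-(tert-butyldimethylsilyloxy)-2-methylbut-2-en-1-ol
Product: 20 (E)-(4-bromo-3-methylbut-2-en-1-yloxy)(tert-butyl)dimethylsilane
Conditions: CBr4, PPh3, CH2Cl2, 0 °C
Reagents that add atoms: carbon tetrabromide, BrC(Br)(Br)Br
Why: Appel bromination of a primary allylic alcohol under neutral conditions, which keeps the silyl ether and the alkene geometry.

Step 15
Reactants: 16 6α-(tert-butyldimethylsilyloxy)-11-(phenylsulfonyl)drim-8(12)-ene, 20 (E)-(4-bromo-3-methylbut-2-en-1-yloxy)(tert-butyl)dimethylsilane
Product: 21 6α,15-bis(tert-butyldimethylsilyloxy)-11-(phenylsulfonyl)labda-8(17),13E-diene (both C11 epimers)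
Conditions: n-BuLi, THF/HMPA, −78 °C; then 20, −78 → −20 °C
Reagents that add atoms: none
Why: Julia-type alkylation of an α-sulfonyl carbanion with a primary allylic bromide (SN2, alkene geometry retained); it forms C11–C12. The new C11 centre is removed in the next step.

Step 16
Reactants: 21 6α,15-bis(tert-butyldimethylsilyloxy)-11-(phenylsulfonyl)labda-8(17),13E-diene
Product: 22 6α,15-bis(tert-butyldimethylsilyloxy)labda-8(17),13E-diene
Conditions: Na(Hg) (6%), Na2HPO4, MeOH/THF, −20 °C → rt
Reagents that add atoms: none
Why: Reductive desulfonylation by electron transfer, C–S cleavage and protonation; the phosphate buffer suppresses base-induced elimination, and alkenes and silyl ethers are untouched.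

Step 17
Reactants: 22 6α,15-bis(tert-butyldimethylsilyloxy)labda-8(17),13E-diene
Product: 23 labda-8(17),13E-diene-6α,15-diol
Conditions: Bu4NF, THF, rt → 50 °C
Reagents that add atoms: none
Why: Fluoride cleavage of both silyl ethers; the hindered 6α-ether needs the higher temperature, which the diol tolerates.

Step 18
Reactants: 23 labda-8(17),13E-diene-6α,15-diol
Product: 24 (13R,14R)-13,14-epoxylabd-8(17)-ene-6α,15-diol
Conditions: Ti(OiPr)4, D-(−)-diethyl tartrate, t-BuOOH, 4 Å MS, CH2Cl2, −20 °C
Reagents that add atoms: tert-butyl hydroperoxide, CC(C)(C)OO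
Why: Sharpless asymmetric epoxidation; by the empirical rule the D-tartrate complex converts a geraniol-type (E)-allylic alcohol into the (2R,3R)-type epoxy alcohol, here 13R,14R, independent of the remote ring. Only the allylic alkene binds to titanium, so the exocyclic alkene is not touched.

Step 19
Reactants: 24 (13R,14R)-13,14-epoxylabd-8(17)-ene-6α,15-diol
Product: 25 (13R,14S)-13,14-epoxy-15-iodolabd-8(17)-en-6α-ol
Conditions: I2, PPh3, imidazole, THF, 0 °C
Reagents that add atoms: iodine, II
Why: Garegg–Samuelsson iodination; the primary alcohol reacts far faster than the hindered secondary 6α-hydroxyl, and the buffered medium spares the epoxide (the change to 14S is a priority change only).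

Step 20
Reactants: 25 (13R,14S)-13,14-epoxy-15-iodolabd-8(17)-en-6α-ol
Product: 26 (13R)-labda-8(17),14-diene-6α,13-diol
Conditions: Zn dust, EtOH, reflux; aq. NH4Cl
Reagents that add atoms: none
Why: Zinc inserts into the C–I bond and β-elimination opens the epoxide, the reductive transposition known from the epoxygeraniol-to-linalool sequence. The C13–O bond is not touched, so the 13R configuration is retained.

Step 21
Reactants: 26 (13R)-labda-8(17),14-diene-6α,13-diol
Product: 27 (13R)-8α,17-epoxylabd-14-ene-6α,13-diol
Conditions: mCPBA, NaHCO3, CH2Cl2, 0 °C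
Reagents that add atoms: 3-chloroperbenzoic acid, OOC(=O)c1cccc(Cl)c1
Why: Prilezhaev epoxidation; the 1,1-disubstituted alkene is more electron-rich than the vinyl group, and the peracid should approach from the α face, away from the axial C10 methyl, as in manool-type dienes.

Step 22
Reactants: 27 (13R)-8α,17-epoxylabd-14-ene-6α,13-diol
Product: 28 (13R)-labd-14-ene-6α,8α,13-triol
Conditions: LiAlH4, THF, 0 °C → reflux
Reagents that add atoms: none
Why: SN2 opening of the spiro-epoxide by hydride at the primary C17 leaves the oxygen on C8 in the α (equatorial) position and makes the axial 8β-methyl; the vinyl carbinol is inert to the reagent.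

Step 23
Reactants: 28 (13R)-labd-14-ene-6α,8α,13-triol, 29 angelic acid
Product: 31 6α-angeloyloxy-(13R)-labd-14-ene-8α,13-diol (CNP0203829.1), via angelic 2,4,6-trichlorobenzoic anhydride 30 (not isolated)
Conditions: 29, 2,4,6-trichlorobenzoyl chloride, Et3N, toluene, rt; then 28, 80 °C
Reagents that add atoms: 2,4,6-trichlorobenzoyl chloride, O=C(Cl)c1c(Cl)cc(Cl)cc1Cl (acyl group held in 30, not in 31)
Why: Yamaguchi-type esterification through the mixed anhydride; only the secondary 6α-hydroxyl is acylated, and the two tertiary alcohols stay free. Working without a nucleophilic catalyst or a free acid chloride is the usual way to keep the Z geometry of an angelate.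

## Compound list

1 | dihydro-β-ionone, 4-(2,6,6-trimethylcyclohex-1-en-1-yl)butan-2-one | CC(=O)CCC1=C(C)CCCC1(C)C | starting material
2 | dimethyl carbonate | COC(=O)OC | starting material
3 | methyl 3-oxo-5-(2,6,6-trimethylcyclohex-1-en-1-yl)pentanoate | COC(=O)CC(=O)CCC1=C(C)CCCC1(C)C | intermediate
4 | (−)-8-phenylmenthol, (1R,2S,5R)-5-methyl-2-(2-phenylpropan-2-yl)cyclohexan-1-ol | O[C@H]1[C@H](C(C)(C)c2ccccc2)CC[C@@H](C)C1 | starting material
5 | (1R,2S,5R)-8-phenylmenthyl 3-oxo-5-(2,6,6-trimethylcyclohex-1-en-1-yl)pentanoate | CC1=C(CCC(=O)CC(=O)O[C@H]2[C@H](C(C)(C)c3ccccc3)CC[C@@H](C)C2)C(C)(C)CCC1 | intermediate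
6 | 8-phenylmenthyl 8-oxo-12-nordrim-5-en-11-oate (9α-H, 10β-methyl) | O=C(O[C@H]2[C@H](C(C)(C)c4ccccc4)CC[C@@H](C)C2)[C@@H]1[C@@]3(C)CCCC(C)(C)C3=CCC1=O | intermediate
7 | 8-phenylmenthyl 8-(trifluoromethylsulfonyloxy)-12-nordrima-5,8-dien-11-oate (10β-methyl) | O=C(O[C@H]5[C@H](C(C)(C)c6ccccc6)CC[C@@H](C)C5)C1=C(OS(=O)(=O)C(F)(F)F)CC=C2[C@]1(C)CCCC2(C)C | intermediate
8 | 8-phenylmenthyl drima-5,8-dien-11-oate (10β-methyl) | O=C(O[C@H]5[C@H](C(C)(C)c6ccccc6)CC[C@@H](C)C5)C1=C(C)CC=C2[C@]1(C)CCCC2(C)C | intermediate
9 | C6 alkylborane, 8-phenylmenthyl 6α-boranyldrim-8-en-11-oate (5α-H) | O=C(O[C@H]5[C@H](C(C)(C)c6ccccc6)CC[C@@H](C)C5)C1=C(C)C[C@H](B)[C@H]2C(C)(C)CCC[C@]12C | intermediate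
10 | 8-phenylmenthyl 6α-hydroxydrim-8-en-11-oate (5α-H) | O=C(O[C@H]5[C@H](C(C)(C)c6ccccc6)CC[C@@H](C)C5)C1=C(C)C[C@H](O)[C@H]2C(C)(C)CCC[C@]12C | intermediate
11 | 8-phenylmenthyl 6α-(tert-butyldimethylsilyloxy)drim-8-en-11-oate | O=C(O[C@H]5[C@H](C(C)(C)c6ccccc6)CC[C@@H](C)C5)C1=C(C)C[C@H](O[Si](C)(C)C(C)(C)C)[C@H]2C(C)(C)CCC[C@]12C | intermediate
12 | lithium dienolate of 11 (C11=C9 and C8=C12) | [Li+].[O-]C(O[C@H]5[C@H](C(C)(C)c6ccccc6)CC[C@@H](C)C5)=C1C(=C)C[C@H](O[Si](C)(C)C(C)(C)C)[C@H]2C(C)(C)CCC[C@]12C | intermediate
13 | 8-phenylmenthyl 6α-(tert-butyldimethylsilyloxy)drim-8(12)-en-11-oate (9α-H) | O=C(O[C@H]5[C@H](C(C)(C)c6ccccc6)CC[C@@H](C)C5)[C@@H]1[C@@]2(C)CCCC(C)(C)[C@@H]2[C@@H](O[Si](C)(C)C(C)(C)C)CC1=C | intermediate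
14 | 6α-(tert-butyldimethylsilyloxy)drim-8(12)-en-11-ol | OC[C@@H]1[C@@]2(C)CCCC(C)(C)[C@@H]2[C@@H](O[Si](C)(C)C(C)(C)C)CC1=C | intermediate
15 | 6α-(tert-butyldimethylsilyloxy)-11-(phenylthio)drim-8(12)-ene | c3ccccc3SC[C@@H]1[C@@]2(C)CCCC(C)(C)[C@@H]2[C@@H](O[Si](C)(C)C(C)(C)C)CC1=C | intermediate
16 | 6α-(tert-butyldimethylsilyloxy)-11-(phenylsulfonyl)drim-8(12)-ene | O=S(=O)(c3ccccc3)C[C@@H]1[C@@]2(C)CCCC(C)(C)[C@@H]2[C@@H](O[Si](C)(C)C(C)(C)C)CC1=C | intermediate
17 | prenol, 3-methylbut-2-en-1-ol | CC(C)=CCO | starting material
18 | tert-butyldimethyl(3-methylbut-2-en-1-yloxy)silane | CC(C)=CCO[Si](C)(C)C(C)(C)C | intermediate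
19 | (E)-4-(tert-butyldimethylsilyloxy)-2-methylbut-2-en-1-ol | OC/C(C)=C/CO[Si](C)(C)C(C)(C)C | intermediate
20 | (E)-(4-bromo-3-methylbut-2-en-1-yloxy)(tert-butyl)dimethylsilane | BrC/C(C)=C/CO[Si](C)(C)C(C)(C)C | intermediate
21 | 6α,15-bis(tert-butyldimethylsilyloxy)-11-(phenylsulfonyl)labda-8(17),13E-diene (both C11 epimers) | CC(C)(C)[Si](C)(C)OC/C=C(\C)CC(S(=O)(=O)c3ccccc3)[C@@H]1[C@@]2(C)CCCC(C)(C)[C@@H]2[C@@H](O[Si](C)(C)C(C)(C)C)CC1=C | intermediate
22 | 6α,15-bis(tert-butyldimethylsilyloxy)labda-8(17),13E-diene | CC(C)(C)[Si](C)(C)OC/C=C(\C)CC[C@@H]1[C@@]2(C)CCCC(C)(C)[C@@H]2[C@@H](O[Si](C)(C)C(C)(C)C)CC1=C | intermediate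
23 | labda-8(17),13E-diene-6α,15-diol | OC/C=C(\C)CC[C@@H]1[C@@]2(C)CCCC(C)(C)[C@@H]2[C@@H](O)CC1=C | intermediate
24 | (13R,14R)-13,14-epoxylabd-8(17)-ene-6α,15-diol | OC[C@H]1O[C@]1(C)CC[C@@H]2[C@@]3(C)CCCC(C)(C)[C@@H]3[C@@H](O)CC2=C | intermediate
25 | (13R,14S)-13,14-epoxy-15-iodolabd-8(17)-en-6α-ol | IC[C@H]1O[C@]1(C)CC[C@@H]2[C@@]3(C)CCCC(C)(C)[C@@H]3[C@@H](O)CC2=C | intermediate
26 | (13R)-labda-8(17),14-diene-6α,13-diol | C=C[C@](C)(O)CC[C@@H]1[C@@]2(C)CCCC(C)(C)[C@@H]2[C@@H](O)CC1=C | intermediate
27 | (13R)-8α,17-epoxylabd-14-ene-6α,13-diol | C=C[C@](C)(O)CC[C@@H]1[C@@]2(C)CCCC(C)(C)[C@@H]2[C@@H](O)C[C@@]1(C3)O3 | intermediate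
28 | (13R)-labd-14-ene-6α,8α,13-triol | C=C[C@](C)(O)CC[C@@H]1[C@@]2(C)CCCC(C)(C)[C@@H]2[C@@H](O)C[C@@]1(C)O | intermediate
29 | angelic acid, (Z)-2-methylbut-2-enoic acid | C/C=C(/C)C(=O)O | starting material
30 | angelic 2,4,6-trichlorobenzoic anhydride | C/C=C(/C)C(=O)OC(=O)c1c(Cl)cc(Cl)cc1Cl | intermediate
31 | 6α-angeloyloxy-(13R)-labd-14-ene-8α,13-diol (CNP0203829.1) | C=C[C@](C)(O)CC[C@@H]1[C@@]2(C)CCCC(C)(C)[C@@H]2[C@@H](OC(=O)/C(C)=C\C)C[C@@]1(C)O | target

## Step count and least certain steps

Total step count: 23. Longest linear sequence: 20 (steps 1–11 and 15–23); steps 12–14 form the three-step branch to bromide 20.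

Step 3 (key step). The most likely failure is slow addition of the C9 radical to the fully substituted C10. That would let further oxidation of the enolisable product, or radical coupling, compete with ring closure. Facial discrimination by the auxiliary may also be incomplete with so congested an alkene. The fallback replaces the oxidative manifold by a halogen atom-transfer chain, in which a slow ring closure costs only time because no oxidant is present. It sets out from 5. Bromination at C9 (NBS, Mg(ClO4)2 cat.) would give (1R,2S,5R)-8-phenylmenthyl 2-bromo-3-oxo-5-(2,6,6-trimethylcyclohex-1-en-1-yl)pentanoate F1. Et3B/O2 with Yb(OTf)3 would then start the 6-endo bromine atom-transfer cyclisation to 8-phenylmenthyl 5-bromo-8-oxo-12-nordriman-11-oate F2. DBU would remove HBr toward C6, the only carbon with a β-hydrogen, and the sequence returns to the route at 6.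

Step 6. Hydroboration of the C5=C6 alkene beside the gem-dimethyl C4 may be sluggish, so that reduction of the ester begins to compete, or attack may not be exclusively from the α face. The fallback sets out from 8. Peracid epoxidation from the α face would give 8-phenylmenthyl 5α,6α-epoxydrim-8-en-11-oate F3. Cp2TiCl (trivalent titanium, made from Cp2TiCl2 and zinc) with 1,4-cyclohexadiene would open it homolytically to the tertiary C5 radical with oxygen left on C6. Hydrogen-atom transfer to the α face of that radical returns to the route at 10.

Step 8. Deprotonation may occur at the ring methylene C7 instead of the C12 methyl, the dienolate may be protonated at its γ-terminus and return the conjugated ester, or the C6 silyloxy group may be lost by vinylogous elimination. The fallback is photochemical deconjugation. It sets out from 11: irradiation at 254 nm with a catalytic amine would cause a 1,5-hydrogen shift from the C12 methyl, which is syn to the ester, to the carbonyl oxygen. Ketonisation of the photodienol at C9 returns to the route at 13. No strong base is involved and no new compound is made.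

Step 15. The C11 carbanion is flanked by the tertiary C9 and the quaternary C10, so alkylation may be slow and proton transfer or elimination of the bromide may take over. The fallback reverses the way C11 is activated and sets out from 14. Appel bromination would give 11-bromo-6α-(tert-butyldimethylsilyloxy)drim-8(12)-ene F4, and magnesium would convert it into [6α-(tert-butyldimethylsilyloxy)drim-8(12)-en-11-yl]magnesium bromide F5. Coupling of F5 with 20 under Li2CuCl4 catalysis (SN2 at the primary allylic bromide) returns to the route at 22 and bypasses compounds 15, 16 and 21.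

Step 21. Epoxidation may not be fully selective for the α face of the exocyclic alkene, or the vinyl group may begin to react. The fallback is a radical hydration and sets out from 26. Mukaiyama hydration with Mn(dpm)3, PhSiH3 and O2 would put a hydrogen atom on C17 and trap the tertiary C8 radical with oxygen from the equatorial α direction, away from the C10 methyl. It returns to the route at 28, replaces steps 21 and 22, and makes no new compound.

Step 23. At 80 °C the Z alkene may isomerise to the tiglate, or acylation of the 6α-hydroxyl, which lies next to the equatorial methyl on C4, may be slow. The fallback builds the Z alkene in place and sets out from 28. Carbodiimide esterification with the saturated 2-[bis(2,2,2-trifluoroethoxy)phosphoryl]propanoic acid would give (13R)-8α,13-dihydroxylabd-14-en-6α-yl 2-[bis(2,2,2-trifluoroethoxy)phosphoryl]propanoate F6. Still–Gennari olefination of F6 with acetaldehyde (KN(SiMe3)2, 18-crown-6, −78 °C; extra base for the two tertiary hydroxyls) returns to the route at 31.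

## Further compounds

F1 | step 3 | (1R,2S,5R)-8-phenylmenthyl 2-bromo-3-oxo-5-(2,6,6-trimethylcyclohex-1-en-1-yl)pentanoate (both C2 epimers) | CC1=C(CCC(=O)C(Br)C(=O)O[C@H]2[C@H](C(C)(C)c3ccccc3)CC[C@@H](C)C2)C(C)(C)CCC1
F2 | step 3 | 8-phenylmenthyl 5-bromo-8-oxo-12-nordriman-11-oate (9α-H, 10β-methyl, C5 not defined) | O=C(O[C@H]5[C@H](C(C)(C)c6ccccc6)CC[C@@H](C)C5)[C@@H]1[C@@]2(C)CCCC(C)(C)C2(Br)CCC1=O
F3 | step 6 | 8-phenylmenthyl 5α,6α-epoxydrim-8-en-11-oate | O=C(O[C@H]5[C@H](C(C)(C)c6ccccc6)CC[C@@H](C)C5)C1=C(C)C[C@@H]3O[C@@]32C(C)(C)CCC[C@]12C
F0 | step 8 | none | none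
F4 | step 15 | 11-bromo-6α-(tert-butyldimethylsilyloxy)drim-8(12)-ene | BrC[C@@H]1[C@@]2(C)CCCC(C)(C)[C@@H]2[C@@H](O[Si](C)(C)C(C)(C)C)CC1=C
F5 | step 15 | [6α-(tert-butyldimethylsilyloxy)drim-8(12)-en-11-yl]magnesium bromide | Br[Mg]C[C@@H]1[C@@]2(C)CCCC(C)(C)[C@@H]2[C@@H](O[Si](C)(C)C(C)(C)C)CC1=C
F0 | step 21 | none | none
F6 | step 23 | (13R)-8α,13-dihydroxylabd-14-en-6α-yl 2-[bis(2,2,2-trifluoroethoxy)phosphoryl]propanoate | C=C[C@](C)(O)CC[C@@H]1[C@@]2(C)CCCC(C)(C)[C@@H]2[C@@H](OC(=O)C(C)P(=O)(OCC(F)(F)F)OCC(F)(F)F)C[C@@]1(C)O
A1 | alternative 1 | (S,5E,9E)-6,10,14-trimethyl-8-(triisopropylsilyloxy)pentadeca-5,9,13-trien-2-one | CC(=O)CC/C=C(\C)C[C@H](O[Si](C(C)C)(C(C)C)C(C)C)/C=C(\C)CCC=C(C)C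
A2 | alternative 1 | 6α-(triisopropylsilyloxy)-8α,13-epoxy-14,15-dinorlabd-12-ene | CC1=CC[C@@H]2[C@@]3(C)CCCC(C)(C)[C@@H]3[C@@H](O[Si](C(C)C)(C(C)C)C(C)C)C[C@@]2(C)O1
A3 | alternative 2 | 4-(tert-butyldimethylsilyloxy)-4-methylcyclohexa-2,5-dien-1-one | CC1(O[Si](C)(C)C(C)(C)C)C=CC(=O)C=C1
A4 | alternative 2 | [2-(2-methyl-1,3-dioxolan-2-yl)ethyl]magnesium bromide | CC1(CC[Mg]Br)OCCO1
A5 | alternative 2 | ring B enone with 8α-silyloxy group, C9 ketal side chain and C10 methyl (trans, trans) | CC1(CC[C@@H]2[C@@H](C)C(=O)C=C[C@@]2(C)O[Si](C)(C)C(C)(C)C)OCCO1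
A6 | alternative 3 | N-acyl oxazolidinone of (2E,8Z,10Z)-9,11-bis(tert-butyldimethylsilyloxy)-3,7,7-trimethyldodeca-2,8,10-trienoic acid | O=C1OCCN1C(=O)/C=C(\C)CCCC(C)(C)/C=C(O[Si](C)(C)C(C)(C)C)/C=C(/C)O[Si](C)(C)C(C)(C)C
A7 | alternative 3 | N-acyl oxazolidinone of trans-fused 6,8α-bis(tert-butyldimethylsilyloxy)drim-6-en-11-oic acid | O=C1OCCN1C(=O)[C@@H]2[C@@]3(C)CCCC(C)(C)[C@@H]3C(O[Si](C)(C)C(C)(C)C)=C[C@@]2(C)O[Si](C)(C)C(C)(C)C
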